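The numbers in the tables were generated by integration with made-up constants, and the scatter is random.

Do we wait at 6.0 d, or do something to this flask?

- elm: starting material 0.50 M; reagent 0.90 M; free catalyst 2.9 mM; impurity 1.2 mM; the very flask that is asked about, followed so far
- flask: starting material 0.50 M; reagent 0.900 M; free catalyst 2.9 mM; impurity 1.2 mM; time 6.0 d

elm run (percent of the starting material charged)

| time / h | product / % | starting material / % |
|---|---|---|
| 6.00 | 19.1 | 80.5 |
| 15.0 | 27.0 | 72.3 |
| 40.0 | 31.8 | 68.5 |
| 96.0 | 32.3 | 67.2 |

(scatter of a reading: 0.5 percentage points)

- red: at 6.0 d add reagent, 50.0% of the amount charged, then wait 12 d
- green: at 6.0 d take out 90% of the product then present, then wait 12 d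
- amber: at 6.0 d add free catalyst, 50.0% of the amount charged, then wait 12 d
- ochre: change nothing and wait 12 d more

* product, in percent of the starting material first charged, at 6.0 d
* which option adds most product ("none" when 2 percentage points or less is all one gets) (red / green / amber / ochre / none)
* product present, with what was taken out counted in, in percent of the starting material first charged, after red
* product present, with what was taken out counted in, in percent of the starting material first charged, after amber

- product that was removed still counts
- additions bring no volume worth counting

**What do the readings show?** In the elm run, which is this flask so far, product climbs and then stands. Starting material stands with it, at 67.2%.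

**How do you measure a stop?** By the gap to the last product reading. That gap is 13 percentage points at 6.00 h and 5.3 points at 15.0 h, so it halves in 6.84 h. I call this the stall half-life: the time in which the gap to the plateau halves.

**Is it constant?** Not by these readings. From the start to 6.00 h, the same reckoning reads 4.65 h, which is shorter. So I count with the longer reading, to be safe.

**What stands at 6.0 d?** That time holds 21.1 stall half-lives. So I commit to the last reading, 32.3%, and I drop ochre.

**Then what stopped it?** The count does not say. Suppose the impurity takes catalyst one for one. That still leaves 1.70 mM. Reagent is never read. If one reagent goes per product, which I assume, product accounts for 0.161 M of its 0.900 M. A lengthening half-life hints at reagent lost unseen, though this is a guess.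

**Your choice?** Red. Scaling the plateau with the total reagent dose, I reckon 48.4% after red, and I expect amber to stay at the plateau.

The forecast, against my choice, gave 32.4% now, amber as best, 32.6% after red and 48% after amber, holding that “Fresh catalyst restarts it”.

The flask gives 32.8% at 6.0 d. The best option is red, which gains 22 points and reaches 55.2%, while amber stays at 32.8%.

    free catalyst + impurity → spent catalyst (k = 263 /M/min)
    2 reagent → homo dimer (k = 0.00814 /M/min)
    catalyst intermediate B → by-product + catalyst intermediate C (k = 1.07 /min)
    reagent + free catalyst ⇌ catalyst intermediate A (K = 0.580 /M, k = 64.5 /M/min)
    catalyst intermediate C → free catalyst + product (k = 1.69 /min)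
    starting material + catalyst intermediate A ⇌ catalyst intermediate B (K = 3.30 /M, k = 218 /M/min)

By the homo dimer step alone, the first half-life of reagent is 1.14 h, shorter than the stall half-life of 6.84 h. At 144 h this flask holds 0.368 M of homo dimer beside 0.164 M of by-product, with reagent, the limiting reagent, at 0% and free catalyst at 58.6%.

Take the neighbour charged with 0.0072 M of free catalyst. No readings of that neighbour are simulated, so I carry over this flask's stall half-life as an assumption. It counts 21.1 to 6.0 d, so I expect that neighbour to stand still by then, at a height the count does not give. It holds 61.5% product, with reagent at 0%.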